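**Retrosynthetic overview**
1. Target 17 ⇐ bis-MOM ether 16 by acetal cleavage in the last step.
2. Key disconnection is C2–C3 of the pyranone ring: 16 ⇐ 3-formyl-3-hydroxy-2-aryl-2,3-dihydrobenzofuran 14 by an α-ketol (acyloin) 1,2-shift that inserts the formyl carbon (future C3) between C2 and the carbinol carbon (future C4), a one-carbon ring expansion of furan to pyranone.
3. Enabling feature: the C3 carbinol/C4 aryl ketone pair of the pyranone ring is the α-ketol isomer of a formyl carbinol, and the neighbouring C2 is a benzylic carbon bearing O1 (high migratory aptitude); the carbinol centre of 14 is relayed to C3 and C2 migrates with retention.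
4. 14 ⇐ aryldiazoacetate 10 by Rh(II)-catalysed enantioselective 1,5 C–H insertion into the O1–CH2Ar bond (dihydrofuran ring, sets C2), enolate hydroxylation anti to the aryl group, and ester → aldehyde.
5. 10 ⇐ 2,4-dihydroxyphenylacetic acid (diiodination, a temporary lactone to tell the two phenols apart, double Stille prenylation) + 4-(methoxymethoxy)benzyl alcohol (Mitsunobu); ring order: temporary lactone → dihydrofuran (step 9) → pyranone (step 12).

Key step: step 12

Remark: the sense of induction of Rh2(R-PTTL)4 in step 9 is assigned by analogy with simpler o-benzyloxyaryl diazoacetates; if a test run gives the (2R)-ester, the enantiomeric catalyst Rh2(S-PTTL)4 is used and nothing else changes.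

**Route**

Step 1
Reactants: 1 2,4-dihydroxyphenylacetic acid
Product: 2 2-(2,4-dihydroxy-3,5-diiodophenyl)acetic acid
Conditions: NIS (2.1 equiv), MeCN, 0 °C → rt
Reagents that add atoms: N-iodosuccinimide, O=C1CCC(=O)N1I
Why: Electrophilic aromatic iodination should go only to C3 and C5, the two positions ortho/para to both hydroxyls, because C6 is meta to both.

Step 2
Reactants: 2 2-(2,4-dihydroxy-3,5-diiodophenyl)acetic acid
Product: 3 6-hydroxy-5,7-diiodo-1-benzofuran-2(3H)-one
Conditions: TsOH·H2O (5 mol %), toluene, reflux, azeotropic removal of water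
Reagents that add atoms: none
Why: Acid-catalysed lactonisation of the o-hydroxyphenylacetic acid ties up the 2-hydroxyl (the future O1) in a five-membered lactone and leaves only the 4-hydroxyl free.

Step 3
Reactants: 3 6-hydroxy-5,7-diiodo-1-benzofuran-2(3H)-one
Product: 4 5,7-diiodo-6-(methoxymethoxy)-1-benzofuran-2(3H)-one
Conditions: MOMCl (1.1 equiv), i-Pr2NEt (1.2 equiv), CH2Cl2, 0 °C
Reagents that add atoms: chloromethyl methyl ether, COCCl
Why: Williamson-type O-alkylation should take the acidic 2,6-diiodophenol selectively, since the amine base does not enolise the lactone appreciably.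

Step 4
Reactants: 4 5,7-diiodo-6-(methoxymethoxy)-1-benzofuran-2(3H)-one
Product: 5 6-(methoxymethoxy)-5,7-bis(3-methylbut-2-en-1-yl)-1-benzofuran-2(3H)-one
Conditions: tributyl(3-methylbut-2-en-1-yl)stannane (2.6 equiv), Pd(PPh3)4 (10 mol %), DMF, 90 °C
Reagents that add atoms: tributyl(3-methylbut-2-en-1-yl)stannane, CCCC[Sn](CCCC)(CCCC)CC=C(C)C
Why: Twofold Stille coupling under base-free conditions should spare the lactone, and reductive elimination at the less hindered CH2 terminus of the allyl group should give the linear prenyl isomer at both positions.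

Step 5
Reactants: 5 6-(methoxymethoxy)-5,7-bis(3-methylbut-2-en-1-yl)-1-benzofuran-2(3H)-one
Product: 6 methyl 2-[2-hydroxy-4-(methoxymethoxy)-3,5-bis(3-methylbut-2-en-1-yl)phenyl]acetate
Conditions: NaOMe (1.05 equiv), MeOH, 0 °C; then AcOH (1.05 equiv); used without heating or acid
Reagents that add atoms: sodium methoxide, C[O-].[Na+]
Why: Methanolysis (transesterification) of the aryl lactone should be fast and complete because the phenoxide is a good leaving group, and it frees exactly the hydroxyl that becomes O1.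

Step 6
Reactants: 7 4-(methoxymethoxy)benzaldehyde
Product: 8 [4-(methoxymethoxy)phenyl]methanol
Conditions: NaBH4 (1.0 equiv), MeOH, 0 °C
Reagents that add atoms: none
Why: Borohydride reduction of an aromatic aldehyde is reliable and leaves the acetal untouched.

Step 7
Reactants: 6 methyl 2-[2-hydroxy-4-(methoxymethoxy)-3,5-bis(3-methylbut-2-en-1-yl)phenyl]acetate; 8 [4-(methoxymethoxy)phenyl]methanol
Product: 9 methyl 2-[4-(methoxymethoxy)-2-{[4-(methoxymethoxy)phenyl]methoxy}-3,5-bis(3-methylbut-2-en-1-yl)phenyl]acetate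
Conditions: PPh3 (1.3 equiv), DIAD (1.3 equiv), THF, 0 °C → rt
Reagents that add atoms: none
Why: Mitsunobu etherification of the phenol with the primary benzylic alcohol forms the O1–CH2Ar bond under neutral conditions, which avoids relactonisation of the phenoxide.

Step 8
Reactants: 9 methyl 2-[4-(methoxymethoxy)-2-{[4-(methoxymethoxy)phenyl]methoxy}-3,5-bis(3-methylbut-2-en-1-yl)phenyl]acetate
Product: 10 methyl 2-diazo-2-[4-(methoxymethoxy)-2-{[4-(methoxymethoxy)phenyl]methoxy}-3,5-bis(3-methylbut-2-en-1-yl)phenyl]acetate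
Conditions: p-ABSA (1.3 equiv), DBU (1.5 equiv), MeCN, 0 °C → rt
Reagents that add atoms: 4-acetamidobenzenesulfonyl azide, CC(=O)Nc1ccc(cc1)S(=O)(=O)N=[N+]=[N-]
Why: Regitz diazo transfer to the arylacetate is the standard entry to aryldiazoacetates, and the prenyl alkenes and acetals are inert to the sulfonyl azide at room temperature.

Step 9
Reactants: 10 methyl 2-diazo-2-[4-(methoxymethoxy)-2-{[4-(methoxymethoxy)phenyl]methoxy}-3,5-bis(3-methylbut-2-en-1-yl)phenyl]acetate
Product: 11 methyl (2S,3R)-6-(methoxymethoxy)-2-[4-(methoxymethoxy)phenyl]-5,7-bis(3-methylbut-2-en-1-yl)-2,3-dihydro-1-benzofuran-3-carboxylate (2,3-cis)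
Conditions: Rh2(R-PTTL)4 (1 mol %), toluene, −60 °C
Reagents that add atoms: none
Why: Rh(II)-carbene intramolecular 1,5 C–H insertion: the donor/acceptor carbenoid inserts into the benzylic C–H bond next to O1, which is activated by the ether oxygen and the p-alkoxyphenyl ring and is the only C–H bond within reach, and so closes the dihydrofuran ring, while the chiral N-phthaloyl-tert-leucinate ligand sphere selects one enantiotopic hydrogen and sets C2 (catalyst control); the cis relation at C3 follows from the insertion transition state and is erased in step 10.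

Step 10
Reactants: 11 methyl (2S,3R)-6-(methoxymethoxy)-2-[4-(methoxymethoxy)phenyl]-5,7-bis(3-methylbut-2-en-1-yl)-2,3-dihydro-1-benzofuran-3-carboxylate
Product: 13 methyl (2R,3S)-3-hydroxy-6-(methoxymethoxy)-2-[4-(methoxymethoxy)phenyl]-5,7-bis(3-methylbut-2-en-1-yl)-2,3-dihydro-1-benzofuran-3-carboxylate, via potassium enolate 12 (not isolated)
Conditions: KHMDS (1.2 equiv), THF, −78 °C; then 2-(benzenesulfonyl)-3-phenyloxaziridine (1.5 equiv), −78 °C; then AcOH (1.2 equiv)
Reagents that add atoms: 2-(benzenesulfonyl)-3-phenyloxaziridine, O=S(=O)(c1ccccc1)N1OC1c1ccccc1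
Why: Electrophilic enolate hydroxylation with an N-sulfonyloxaziridine: the planar enolate 12 should be attacked on the face anti to the C2 aryl group (substrate control), so that the tertiary hydroxyl ends trans and the ester cis to that aryl group, and the low temperature should keep the enolate from opening the ring by β-elimination of the phenoxide; the C2 descriptor changes from S to R only through the CIP priorities.

Step 11
Reactants: 13 methyl (2R,3S)-3-hydroxy-6-(methoxymethoxy)-2-[4-(methoxymethoxy)phenyl]-5,7-bis(3-methylbut-2-en-1-yl)-2,3-dihydro-1-benzofuran-3-carboxylate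
Product: 14 (2R,3S)-3-hydroxy-6-(methoxymethoxy)-2-[4-(methoxymethoxy)phenyl]-5,7-bis(3-methylbut-2-en-1-yl)-2,3-dihydro-1-benzofuran-3-carbaldehyde
Conditions: DIBAL-H (2.3 equiv), CH2Cl2, −78 °C; then MeOH, aq potassium sodium tartrate
Reagents that add atoms: none
Why: Partial ester reduction with DIBAL-H: the tertiary hydroxyl is first turned into an aluminium alkoxide that chelates the tetrahedral hemiacetal aluminate, which should be stable at −78 °C and release the aldehyde only on work-up, and no stereocentre is touched.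

Step 12
Reactants: 14 (2R,3S)-3-hydroxy-6-(methoxymethoxy)-2-[4-(methoxymethoxy)phenyl]-5,7-bis(3-methylbut-2-en-1-yl)-2,3-dihydro-1-benzofuran-3-carbaldehyde
Product: 16 (2R,3R)-3-hydroxy-7-(methoxymethoxy)-2-[4-(methoxymethoxy)phenyl]-6,8-bis(3-methylbut-2-en-1-yl)-2,3-dihydro-4H-chromen-4-one, via aluminium alkoxide chelate 15 (not isolated)
Conditions: Al(Ot-Bu)3 (1.1 equiv), toluene, 0 → 40 °C; then aq potassium sodium tartrate
Reagents that add atoms: none
Why: Exchange of one tert-butoxide for the tertiary hydroxyl of 14 gives the five-membered aluminium chelate 15 with the alkoxide and formyl oxygens syn-coplanar, so that the ring bond from the carbinol carbon to C2 lies parallel to the formyl π* orbital and C2 shifts suprafacially to the formyl carbon while the carbinol carbon becomes the C4 aryl ketone (α-ketol or acyloin rearrangement). The closest known reactions are the Lewis-acid- or alkoxide-promoted α-ketol ring enlargements of 1-hydroxycycloalkanecarbaldehydes and of 17-hydroxy-20-oxo steroids (D-homoannulation). The pyranone ring is closed by this 1,2-carbon shift, a one-carbon ring expansion in which the formyl carbon is inserted into the C2–C3 bond of the dihydrofuran ring and the bond between the future C2 and C3 is the only C–C bond formed. C2 migrates with retention, and the new C3 centre is fixed by the carbinol centre of 14, because in the syn chelate C2 can reach only the formyl face on its own side of the chelate plane; with the hydroxyl of 14 trans to the aryl group this places the C3 hydroxyl trans to the C2 aryl group, which is (2R,3R). The step needs migration of C2 instead of the ring-fused aryl carbon and a concerted shift instead of C2–C heterolysis: C2 is an oxygen-bearing benzylic sp3 carbon whose shift gives an aryl ketone conjugated with two ring oxygens, the fused aryl carbon cannot reach the spiro (phenonium-like) geometry of an aryl shift, and the neutral aluminium alkoxide in toluene does not favour ionisation. The change from an aldehyde with a crowded tertiary carbinol to a conjugated, chelated ketol drives the step, and should C2 lose integrity in an ion pair, C3 stays defined and the acid of step 13 would be expected to return C2 to the more stable 2,3-trans arrangement.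

Step 13
Reactants: 16 (2R,3R)-3-hydroxy-7-(methoxymethoxy)-2-[4-(methoxymethoxy)phenyl]-6,8-bis(3-methylbut-2-en-1-yl)-2,3-dihydro-4H-chromen-4-one
Product: 17 lespeflorin B2, (2R,3R)-3,7-dihydroxy-2-(4-hydroxyphenyl)-6,8-bis(3-methylbut-2-en-1-yl)-2,3-dihydro-4H-chromen-4-one
Conditions: 3 M HCl, MeOH, 45 °C
Reagents that add atoms: none
Why: Acid-catalysed acetal solvolysis (MOM cleavage) should free both phenols under conditions in routine use next to o-prenylphenols, dilute acid does not enolise the ketol so C3 is kept, and the 2,3-trans isomer is the thermodynamic one.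

**Compound list**
1 | 2,4-dihydroxyphenylacetic acid | OC(=O)Cc1ccc(O)cc1O | starting material
2 | 2-(2,4-dihydroxy-3,5-diiodophenyl)acetic acid | OC(=O)Cc1cc(I)c(O)c(I)c1O | intermediate
3 | 6-hydroxy-5,7-diiodo-1-benzofuran-2(3H)-one | O=C1Cc2cc(I)c(O)c(I)c2O1 | intermediate
4 | 5,7-diiodo-6-(methoxymethoxy)-1-benzofuran-2(3H)-one | O=C1Cc2cc(I)c(OCOC)c(I)c2O1 | intermediate
5 | 6-(methoxymethoxy)-5,7-bis(3-methylbut-2-en-1-yl)-1-benzofuran-2(3H)-one | O=C1Cc2cc(CC=C(C)C)c(OCOC)c(CC=C(C)C)c2O1 | intermediate
6 | methyl 2-[2-hydroxy-4-(methoxymethoxy)-3,5-bis(3-methylbut-2-en-1-yl)phenyl]acetate | COC(=O)Cc1cc(CC=C(C)C)c(OCOC)c(CC=C(C)C)c1O | intermediate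
7 | 4-(methoxymethoxy)benzaldehyde | COCOc1ccc(C=O)cc1 | starting material
8 | [4-(methoxymethoxy)phenyl]methanol | COCOc1ccc(CO)cc1 | intermediate
9 | methyl 2-[4-(methoxymethoxy)-2-{[4-(methoxymethoxy)phenyl]methoxy}-3,5-bis(3-methylbut-2-en-1-yl)phenyl]acetate | COC(=O)Cc1cc(CC=C(C)C)c(OCOC)c(CC=C(C)C)c1OCc1ccc(OCOC)cc1 | intermediate
10 | methyl 2-diazo-2-[4-(methoxymethoxy)-2-{[4-(methoxymethoxy)phenyl]methoxy}-3,5-bis(3-methylbut-2-en-1-yl)phenyl]acetate | COC(=O)C(=[N+]=[N-])c1cc(CC=C(C)C)c(OCOC)c(CC=C(C)C)c1OCc1ccc(OCOC)cc1 | intermediate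
11 | methyl (2S,3R)-6-(methoxymethoxy)-2-[4-(methoxymethoxy)phenyl]-5,7-bis(3-methylbut-2-en-1-yl)-2,3-dihydro-1-benzofuran-3-carboxylate (2,3-cis) | CC(C)=CCc1cc2c(c(CC=C(C)C)c1OCOC)O[C@H](c1ccc(OCOC)cc1)[C@@H]2C(=O)OC | intermediate
12 | potassium enolate of 11 (C2 stereocentre kept, C3 planar) | CC(C)=CCc1cc2c(c(CC=C(C)C)c1OCOC)O[C@H](c1ccc(OCOC)cc1)C2=C([O-])OC.[K+] | intermediate
13 | methyl (2R,3S)-3-hydroxy-6-(methoxymethoxy)-2-[4-(methoxymethoxy)phenyl]-5,7-bis(3-methylbut-2-en-1-yl)-2,3-dihydro-1-benzofuran-3-carboxylate (hydroxyl trans to the 2-aryl group) | CC(C)=CCc1cc2c(c(CC=C(C)C)c1OCOC)O[C@H](c1ccc(OCOC)cc1)[C@]2(O)C(=O)OC | intermediate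
14 | (2R,3S)-3-hydroxy-6-(methoxymethoxy)-2-[4-(methoxymethoxy)phenyl]-5,7-bis(3-methylbut-2-en-1-yl)-2,3-dihydro-1-benzofuran-3-carbaldehyde | CC(C)=CCc1cc2c(c(CC=C(C)C)c1OCOC)O[C@H](c1ccc(OCOC)cc1)[C@]2(O)C=O | intermediate
15 | di-tert-butoxyaluminium alkoxide of 14 (formyl oxygen chelated to aluminium) | CC(C)=CCc1cc2c(c(CC=C(C)C)c1OCOC)O[C@H](c1ccc(OCOC)cc1)[C@]2(O[Al](OC(C)(C)C)OC(C)(C)C)C=O | intermediate
16 | (2R,3R)-3-hydroxy-7-(methoxymethoxy)-2-[4-(methoxymethoxy)phenyl]-6,8-bis(3-methylbut-2-en-1-yl)-2,3-dihydro-4H-chromen-4-one | CC(C)=CCc1cc2c(c(CC=C(C)C)c1OCOC)O[C@H](c1ccc(OCOC)cc1)[C@@H](O)C2=O | intermediate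
17 | lespeflorin B2, (2R,3R)-3,7-dihydroxy-2-(4-hydroxyphenyl)-6,8-bis(3-methylbut-2-en-1-yl)-2,3-dihydro-4H-chromen-4-one | CC(C)=CCc1cc2c(c(CC=C(C)C)c1O)O[C@H](c1ccc(O)cc1)[C@@H](O)C2=O | target

**Step count**
Total step count: 13. Longest linear sequence: 12 steps (1 → 17 through steps 1–5 and 7–13).

**Steps most likely to fail**

Step 12 (α-ketol ring expansion). What may go wrong is migration of the ring-fused aryl carbon instead of C2, heterolysis of the C2–C bond to an oxocarbenium/enediolate pair with loss of the C2 configuration, or Oppenauer-type hydride transfer from the product alkoxide to unreacted aldehyde. The fallback moves the ring expansion onto a primary carbinyl leaving group instead of the formyl group and reinstalls the C3 oxygen afterwards. It sets out from 13: LiAlH4 in THF should give the 3-(hydroxymethyl)-3-ol diol F1. Selective mesylation of the primary hydroxyl (MsCl, Et3N, −20 °C) should give the hydroxy mesylate F2. A semipinacol (Tiffeneau–Demjanov-type) shift of C2 with retention (LiClO4, CaCO3, THF, 50 °C, or Et2AlCl) should give the (2S)-flavanone F3. Soft enolisation (TMSOTf, Et3N) should give the silyl enol ether F4. Rubottom-type oxidation of F4 with the N-sulfonyloxaziridine anti to the 2-aryl group, followed by mild acid, comes back to the route at 16.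

Step 9 (enantioselective C–H insertion). What may go wrong is weak or reversed enantio-induction on a benzyl ether flanked by two ortho substituents, or diversion of the carbenoid into arene cycloaddition on the benzyl ring. The fallback gives up the insertion and the ring expansion and closes the pyranone through O1 by the epoxychalcone route. It sets out from 7 and purchased 2,4-dihydroxyacetophenone. Iodination with NIS should give 1-(2,4-dihydroxy-3,5-diiodophenyl)ethanone F5. MOMCl with NaH in DMF should give the bis-MOM diiodoacetophenone F6. The Stille conditions of step 4 should give the bis-MOM diprenylacetophenone F7. Claisen–Schmidt condensation with 7 (KOH, EtOH) should give the (E)-chalcone F8. Juliá–Colonna epoxidation (poly-L-leucine, urea–H2O2, DBU, THF), a nucleophilic epoxidation that leaves the prenyl alkenes alone, should give the (2R,3S)-epoxy ketone F9. HCl in MeOH then removes the acetals, and the freed 2'-phenol opens the epoxide at the benzylic carbon (6-endo, inversion) to come back to the route at 17.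

Step 10 (enolate hydroxylation). What may go wrong is β-elimination of the ring phenoxide from the enolate (ring opening to a 2,3-diarylacrylate), addition of the enolate to the sulfonimine by-product, or poor facial selectivity at the crowded tetrasubstituted carbon. The fallback oxidises at the aldehyde level through an enamine instead of through the ester enolate. It sets out from 11: DIBAL-H (1.1 equiv, CH2Cl2, −78 °C) should give the 3-carbaldehyde F10. Secondary-amine-catalysed α-benzoyloxylation with dibenzoyl peroxide should give the tertiary benzoate F11, with oxygen entering anti to the 2-aryl group. Methanolysis (K2CO3, MeOH, 0 °C) comes back to the route at 14.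

**Further compounds**
F1 | step 12 | (2R,3R)-3-(hydroxymethyl)-6-(methoxymethoxy)-2-[4-(methoxymethoxy)phenyl]-5,7-bis(3-methylbut-2-en-1-yl)-2,3-dihydro-1-benzofuran-3-ol | CC(C)=CCc1cc2c(c(CC=C(C)C)c1OCOC)O[C@H](c1ccc(OCOC)cc1)[C@]2(O)CO
F2 | step 12 | [(2R,3R)-3-hydroxy-6-(methoxymethoxy)-2-[4-(methoxymethoxy)phenyl]-5,7-bis(3-methylbut-2-en-1-yl)-2,3-dihydro-1-benzofuran-3-yl]methyl methanesulfonate | CC(C)=CCc1cc2c(c(CC=C(C)C)c1OCOC)O[C@H](c1ccc(OCOC)cc1)[C@]2(O)COS(C)(=O)=O
F3 | step 12 | (2S)-7-(methoxymethoxy)-2-[4-(methoxymethoxy)phenyl]-6,8-bis(3-methylbut-2-en-1-yl)-2,3-dihydro-4H-chromen-4-one | CC(C)=CCc1cc2c(c(CC=C(C)C)c1OCOC)O[C@H](c1ccc(OCOC)cc1)CC2=O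
F4 | step 12 | trimethyl{[(2S)-7-(methoxymethoxy)-2-[4-(methoxymethoxy)phenyl]-6,8-bis(3-methylbut-2-en-1-yl)-2H-chromen-4-yl]oxy}silane | CC(C)=CCc1cc2c(c(CC=C(C)C)c1OCOC)O[C@H](c1ccc(OCOC)cc1)C=C2O[Si](C)(C)C
F5 | step 9 | 1-(2,4-dihydroxy-3,5-diiodophenyl)ethan-1-one | CC(=O)c1cc(I)c(O)c(I)c1O
F6 | step 9 | 1-[3,5-diiodo-2,4-bis(methoxymethoxy)phenyl]ethan-1-one | CC(=O)c1cc(I)c(OCOC)c(I)c1OCOC
F7 | step 9 | 1-[2,4-bis(methoxymethoxy)-3,5-bis(3-methylbut-2-en-1-yl)phenyl]ethan-1-one | CC(=O)c1cc(CC=C(C)C)c(OCOC)c(CC=C(C)C)c1OCOC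
F8 | step 9 | (E)-1-[2,4-bis(methoxymethoxy)-3,5-bis(3-methylbut-2-en-1-yl)phenyl]-3-[4-(methoxymethoxy)phenyl]prop-2-en-1-one | COCOc1ccc(/C=C/C(=O)c2cc(CC=C(C)C)c(OCOC)c(CC=C(C)C)c2OCOC)cc1
F9 | step 9 | [2,4-bis(methoxymethoxy)-3,5-bis(3-methylbut-2-en-1-yl)phenyl][(2R,3S)-3-[4-(methoxymethoxy)phenyl]oxiran-2-yl]methanone | CC(C)=CCc1cc(C(=O)[C@@H]2O[C@H]2c2ccc(OCOC)cc2)c(OCOC)c(CC=C(C)C)c1OCOC
F10 | step 10 | (2S,3R)-6-(methoxymethoxy)-2-[4-(methoxymethoxy)phenyl]-5,7-bis(3-methylbut-2-en-1-yl)-2,3-dihydro-1-benzofuran-3-carbaldehyde | CC(C)=CCc1cc2c(c(CC=C(C)C)c1OCOC)O[C@H](c1ccc(OCOC)cc1)[C@@H]2C=O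
F11 | step 10 | (2R,3S)-3-formyl-6-(methoxymethoxy)-2-[4-(methoxymethoxy)phenyl]-5,7-bis(3-methylbut-2-en-1-yl)-2,3-dihydro-1-benzofuran-3-yl benzoate | CC(C)=CCc1cc2c(c(CC=C(C)C)c1OCOC)O[C@H](c1ccc(OCOC)cc1)[C@]2(OC(=O)c1ccccc1)C=O
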